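## Retrosynthetic overview

1. The target comes from global removal of two aryl tosylates and two acetates from a protected lariciresinol glycerol ether.
2. Its single tetrahydrofuran comes from site-selective reductive opening of ring B (the C7'–O bond beside the alkoxy-aryl ring) of an unsymmetrical pinoresinol-type furofuran; ring A, beside the tosyloxy-aryl ring, stays closed.
3. The furofuran (ring A, then ring B, in one flask) comes from an acyclic epoxy cinnamyl ether by titanocene-mediated epoxide opening, 5-exo radical cyclization and iodine-triggered etherification; the single stereocentre C7 relays C8 and C8'.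
4. The epoxy cinnamyl ether comes from cross-metathesis of an epoxy allyl ether (vanillin: tosylation, vinyl addition, Sharpless kinetic-resolution epoxidation, O-allylation) with a propenylarene that already carries the glycerol unit.
5. The (7''R,8''R)-glycerol aryl ether comes from an Evans syn-aldol of an isoeugenol-derived aryloxyacetyl oxazolidinone with O-tosylvanillin, then reductive auxiliary removal and acetylation.

Locants: C7–C9 belong to the ring A half (C7 is the benzylic ether carbon), C7'–C9' to the benzyl half, C7''–C9'' to the glycerol unit; Ts = 4-methylbenzenesulfonyl.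

Assumption: (S)-4-benzyl-3-(chloroacetyl)oxazolidin-2-one, D-(−)-diisopropyl tartrate and (E)-isoeugenol are bought as such.

## Route

Step 1
Reactants: 1 vanillin (4-hydroxy-3-methoxybenzaldehyde)
Product: 2 4-formyl-2-methoxyphenyl 4-methylbenzenesulfonate (O-tosylvanillin)
Conditions: TsCl (1.1 equiv), Et3N (1.5 equiv), DMAP (5 mol %), CH2Cl2, 0 °C to rt
Reagents that add atoms: 4-methylbenzenesulfonyl chloride, Cc1ccc(cc1)S(Cl)(=O)=O
Why: Phenol O-sulfonylation gives a protecting group that survives every later step, is cleaved by hydroxide at the end, and is electron-withdrawing enough to differentiate the two benzylic ethers in step 11.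

Step 2
Reactants: 2 O-tosylvanillin
Product: 3 rac-4-(1-hydroxyprop-2-en-1-yl)-2-methoxyphenyl 4-methylbenzenesulfonate
Conditions: CH2=CHMgBr (1.1 equiv), THF, −78 °C; aq. NH4Cl
Reagents that add atoms: vinylmagnesium bromide, C=C[Mg]Br
Why: Grignard 1,2-addition to the aldehyde is far faster at −78 °C than attack on the aryl sulfonate; the carbinol is racemic and is resolved in step 3.

Step 3
Reactants: 3 racemic aryl vinyl carbinol
Product: 4 4-[(R)-hydroxy[(2S)-oxiran-2-yl]methyl]-2-methoxyphenyl 4-methylbenzenesulfonate (erythro epoxy alcohol)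
Conditions: Ti(OiPr)4 (0.15 equiv), D-(−)-diisopropyl tartrate (0.2 equiv), t-BuOOH (0.45 equiv, anhydrous), 4 Å molecular sieves, CH2Cl2, −20 °C, stopped near 45% conversion
Reagents that add atoms: tert-butyl hydroperoxide, CC(C)(C)OO
Why: In this Sharpless kinetic-resolution epoxidation the D-tartrate catalyst epoxidises the (S)-carbinol fast and erythro-selectively while (R)-3 is left behind, which fixes C7 of the target (the carbinol descriptor becomes R only because the oxirane carbon now outranks the aryl group).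

Step 4
Reactants: 4 erythro epoxy alcohol
Product: 5 4-[(R)-(allyloxy)[(2S)-oxiran-2-yl]methyl]-2-methoxyphenyl 4-methylbenzenesulfonate
Conditions: NaH (1.2 equiv), allyl bromide (1.5 equiv), Bu4NI (5 mol %), THF, 0 °C to rt
Reagents that add atoms: allyl bromide, C=CCBr
Why: Williamson etherification in aprotic THF with a fast allylic electrophile traps the alkoxide before Payne rearrangement and leaves C7 untouched.

Step 5
Reactants: 6 (E)-isoeugenol [2-methoxy-4-((E)-prop-1-enyl)phenol]; 7 (S)-4-benzyl-3-(chloroacetyl)oxazolidin-2-one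
Product: 8 (S)-4-benzyl-3-{[2-methoxy-4-((E)-prop-1-enyl)phenoxy]acetyl}oxazolidin-2-one
Conditions: K2CO3 (1.5 equiv), NaI (10 mol %), acetone, rt
Reagents that add atoms: none
Why: Williamson SN2 alkylation of the phenoxide by the α-chloro imide installs the future C8''–O–aryl bond and the Evans auxiliary together.

Step 6
Reactants: 8 aryloxyacetyl oxazolidinone; 2 O-tosylvanillin
Product: 10 (S)-4-benzyl-3-[(2S,3R)-3-hydroxy-3-(3-methoxy-4-tosyloxyphenyl)-2-[2-methoxy-4-((E)-prop-1-enyl)phenoxy]propanoyl]oxazolidin-2-one, via Z-dibutylboron enolate 9 (not isolated)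
Conditions: Bu2BOTf (1.2 equiv), iPr2NEt (1.4 equiv), CH2Cl2, −78 to 0 °C; then 2 (1.1 equiv), −78 to 0 °C; pH 7 buffer/MeOH
Reagents that add atoms: none
Why: In this Evans syn-aldol the Z-boron enolate reacts through a Zimmerman–Traxler chair on the face away from the benzyl group of the (S)-auxiliary, setting C8'' and C7'' together as the syn (threo) pair that becomes (7''R,8''R).

Step 7
Reactants: 10 aldol adduct
Product: 11 (1R,2R)-1-(3-methoxy-4-tosyloxyphenyl)-2-[2-methoxy-4-((E)-prop-1-enyl)phenoxy]propane-1,3-diol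
Conditions: LiBH4 (2 equiv), MeOH (2 equiv), THF, 0 °C to rt
Reagents that add atoms: none
Why: Hydride reduction of the activated imide carbonyl cleaves the auxiliary to the primary alcohol without touching the sulfonate, the propenyl group or either stereocentre.

Step 8
Reactants: 11 threo diol
Product: 12 (1R,2R)-1-(3-methoxy-4-tosyloxyphenyl)-2-[2-methoxy-4-((E)-prop-1-enyl)phenoxy]propane-1,3-diyl diacetate
Conditions: Ac2O (3 equiv), pyridine, DMAP (5 mol %), CH2Cl2, rt
Reagents that add atoms: acetic anhydride, CC(=O)OC(C)=O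
Why: Acylation of both hydroxyls keeps free alcohols away from trivalent titanium in step 10 and shuts down ionisation at C7'' in step 11.

Step 9
Reactants: 5 epoxy allyl ether; 12 propenylarene diacetate
Product: 13 (1R,2R)-2-{2-methoxy-4-[(E)-3-{(R)-[3-methoxy-4-(tosyloxy)phenyl][(2S)-oxiran-2-yl]methoxy}prop-1-en-1-yl]phenoxy}-1-[3-methoxy-4-(tosyloxy)phenyl]propane-1,3-diyl diacetate
Conditions: 5 (1.5 equiv), second-generation Grubbs catalyst RuCl2(=CHPh)(PCy3)(H2IMes) (5 mol %), CH2Cl2, 40 °C, argon sweep
Reagents that add atoms: none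
Why: Olefin cross-metathesis of a terminal allyl ether with a propenylarene is driven by loss of propene and gives the conjugated E-alkene; the few percent of C7 epimer from the minor enantiomer of 4 becomes a separable diastereomer here.

Step 10
Reactants: 13 epoxy cinnamyl ether
Product: 15 (1R,2R)-2-{2-methoxy-4-[(1S,3aR,4S,6aR)-4-(3-methoxy-4-tosyloxyphenyl)tetrahydro-1H,3H-furo[3,4-c]furan-1-yl]phenoxy}-1-(3-methoxy-4-tosyloxyphenyl)propane-1,3-diyl diacetate, via benzylic iodide 14 (not isolated)
Conditions: Cp2TiCl2 (2.5 equiv), Zn dust, THF, rt (green Cp2TiCl, decanted from Zn); added to 13 in THF over 1 h, rt; then I2 (1.3 equiv), rt to 60 °C; aq. Na2S2O3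
Reagents that add atoms: none
Why: Titanocene-mediated reductive epoxide opening gives the secondary C8 radical, whose 5-exo cyclization through a chair-like Beckwith–Houk transition state places C9 trans to the C7 aryl and cis to the new benzylic arm (C8 R, C8' R); iodination of the benzylic titanium species and displacement of iodide by the C9 titanium alkoxide then close ring B with the aryl group exo, a radical-polar cascade known for simple epoxy cinnamyl ethers.

Step 11
Reactants: 15 furofuran
Product: 16 (1R,2R)-2-[4-({(3R,4R,5S)-4-(hydroxymethyl)-5-[3-methoxy-4-(tosyloxy)phenyl]oxolan-3-yl}methyl)-2-methoxyphenoxy]-1-[3-methoxy-4-(tosyloxy)phenyl]propane-1,3-diyl diacetate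
Conditions: Et3SiH (5 equiv), BF3·OEt2 (2 equiv), CH2Cl2, −78 to −30 °C; aq. NaHCO3
Reagents that add atoms: none
Why: Proposed new method: site-selective ionic hydrogenation of one benzylic ether of a furofuran, in which BF3 ionises only the C7'–O bond because that cation is stabilised by the para alkoxy group while the C7–O bond and the C7'' acetate sit on rings deactivated by para tosyloxy groups (a σ+ gap worth at least three orders of magnitude in rate) and Et3SiH traps the cation as CH2 before elimination, the closest known reactions being Et3SiH/Lewis-acid reduction of benzylic ethers and 2-aryltetrahydrofurans and the Pd/C hydrogenolysis of pinoresinol to lariciresinol; C7, C8 and C8' are untouched and the trans relation of the C7 aryl to the C8' arm rules out Friedel–Crafts closure.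

Step 12
Reactants: 16 protected lariciresinol glycerol ether
Product: 17 (1R,2R)-1-(4-hydroxy-3-methoxyphenyl)-2-[4-({(3R,4R,5S)-5-(4-hydroxy-3-methoxyphenyl)-4-(hydroxymethyl)oxolan-3-yl}methyl)-2-methoxyphenoxy]propane-1,3-diol (CNP0158473.2)
Conditions: KOH (10 equiv), MeOH/H2O 4:1, argon, 65 °C; then aq. HCl to pH 5
Reagents that add atoms: none
Why: Saponification of the two acetates and hydroxide cleavage of the two aryl sulfonates at sulfur occur in one operation, and all five stereocentres are non-epimerisable ether or carbinol carbons.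

## Compound list

1 | vanillin (4-hydroxy-3-methoxybenzaldehyde) | COc1cc(C=O)ccc1O | starting material
2 | 4-formyl-2-methoxyphenyl 4-methylbenzenesulfonate | COc1cc(C=O)ccc1OS(=O)(=O)c1ccc(C)cc1 | intermediate
3 | rac-4-(1-hydroxyprop-2-en-1-yl)-2-methoxyphenyl 4-methylbenzenesulfonate | COc1cc(C(O)C=C)ccc1OS(=O)(=O)c1ccc(C)cc1 | intermediate
4 | 4-[(R)-hydroxy[(2S)-oxiran-2-yl]methyl]-2-methoxyphenyl 4-methylbenzenesulfonate | COc1cc([C@@H](O)[C@@H]2CO2)ccc1OS(=O)(=O)c1ccc(C)cc1 | intermediate
5 | 4-[(R)-(allyloxy)[(2S)-oxiran-2-yl]methyl]-2-methoxyphenyl 4-methylbenzenesulfonate | COc1cc([C@@H](OCC=C)[C@@H]2CO2)ccc1OS(=O)(=O)c1ccc(C)cc1 | intermediate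
6 | (E)-isoeugenol | C/C=C/c1ccc(O)c(OC)c1 | starting material
7 | (S)-4-benzyl-3-(chloroacetyl)oxazolidin-2-one | O=C(CCl)N1[C@@H](Cc2ccccc2)COC1=O | starting material
8 | (S)-4-benzyl-3-{[2-methoxy-4-((E)-prop-1-enyl)phenoxy]acetyl}oxazolidin-2-one | C/C=C/c1ccc(OCC(=O)N2[C@@H](Cc3ccccc3)COC2=O)c(OC)c1 | intermediate
9 | Z-dibutylboron enolate of 8 (not isolated) | C/C=C/c1ccc(O/C=C(\OB(CCCC)CCCC)N2[C@@H](Cc3ccccc3)COC2=O)c(OC)c1 | intermediate
10 | (S)-4-benzyl-3-[(2S,3R)-3-hydroxy-3-(3-methoxy-4-tosyloxyphenyl)-2-[2-methoxy-4-((E)-prop-1-enyl)phenoxy]propanoyl]oxazolidin-2-one | COc1cc([C@@H](O)[C@@H](C(=O)N2[C@@H](Cc3ccccc3)COC2=O)Oc2ccc(/C=C/C)cc2OC)ccc1OS(=O)(=O)c1ccc(C)cc1 | intermediate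
11 | (1R,2R)-1-(3-methoxy-4-tosyloxyphenyl)-2-[2-methoxy-4-((E)-prop-1-enyl)phenoxy]propane-1,3-diol | COc1cc([C@@H](O)[C@@H](CO)Oc2ccc(/C=C/C)cc2OC)ccc1OS(=O)(=O)c1ccc(C)cc1 | intermediate
12 | 1,3-diacetate of 11 | COc1cc([C@@H](OC(C)=O)[C@@H](COC(C)=O)Oc2ccc(/C=C/C)cc2OC)ccc1OS(=O)(=O)c1ccc(C)cc1 | intermediate
13 | (E)-cinnamyl ether joining 5 and 12, with (R)-C7 and (S)-oxirane | COc1cc([C@@H](OC(C)=O)[C@@H](COC(C)=O)Oc2ccc(/C=C/CO[C@H](c3ccc(OS(=O)(=O)c4ccc(C)cc4)c(OC)c3)[C@@H]3CO3)cc2OC)ccc1OS(=O)(=O)c1ccc(C)cc1 | intermediate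
14 | benzylic iodide, 7'-iodo derivative of 16, both C7' epimers, present as its titanium alkoxide and drawn as the alcohol (not isolated) | COc1cc([C@@H](OC(C)=O)[C@@H](COC(C)=O)Oc2ccc(C(I)[C@H]3CO[C@H](c4ccc(OS(=O)(=O)c5ccc(C)cc5)c(OC)c4)[C@H]3CO)cc2OC)ccc1OS(=O)(=O)c1ccc(C)cc1 | intermediate
15 | exo,exo-furofuran with (1S,3aR,4S,6aR) core, ring A aryl tosylate, ring B aryl carrying the diacetylated glycerol unit | COc1cc([C@@H](OC(C)=O)[C@@H](COC(C)=O)Oc2ccc([C@@H]3[C@H]4CO[C@H](c5ccc(OS(=O)(=O)c6ccc(C)cc6)c(OC)c5)[C@H]4CO3)cc2OC)ccc1OS(=O)(=O)c1ccc(C)cc1 | intermediate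
16 | bis-tosylate diacetate of the target, oxolane (3R,4R,5S) | COc1cc([C@@H](OC(C)=O)[C@@H](COC(C)=O)Oc2ccc(C[C@H]3CO[C@H](c4ccc(OS(=O)(=O)c5ccc(C)cc5)c(OC)c4)[C@H]3CO)cc2OC)ccc1OS(=O)(=O)c1ccc(C)cc1 | intermediate
17 | CNP0158473.2, lariciresinol 4'-O-[threo-(7''R,8''R)-guaiacylglycerol-8''-yl] ether | COc1cc([C@@H](O)[C@@H](CO)Oc2ccc(C[C@H]3CO[C@H](c4ccc(O)c(OC)c4)[C@H]3CO)cc2OC)ccc1O | target

## Step count and risks

Total steps: 12. Longest linear sequence: 8 (steps 5–12 from isoeugenol; equally steps 1–4 and 9–12 from vanillin).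

Most likely to fail:

**Step 10 (radical-polar bicyclization).** The benzylic titanium species may be protonated or eliminate instead of being iodinated and closed. The fallback sets out from 13 and comes back at 16. The same epoxide opening and 5-exo cyclization is run with hydrogen-atom termination instead of iodine (Cp2TiCl, 2.2 equiv, 1,4-cyclohexadiene, THF, rt, dilute acid work-up). This single-ring radical cyclization gives the monocyclic alcohol 16 directly, the 3,4-trans epimer is removed by chromatography, and 15 and step 11 are bypassed. It makes no compound outside the list (none F0).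

**Step 11 (site-selective ring B opening).** Hydride capture may be too slow, giving elimination toward C8' or a sluggish reaction. The fallback sets out from 15 and comes back at 16. Ring B is opened by thiolysis (PhSH 3 equiv, BF3·OEt2 1.5 equiv, CH2Cl2, −78 °C), where the thiol traps the para-alkoxybenzyl cation far faster than a silane, giving the 7'-phenylsulfanyl derivative of 16 F1 as a C7' epimer mixture. Radical desulfurization (Bu3SnH, AIBN, toluene, 100 °C) then cleaves the benzylic C–S bond and leaves tosylates and acetates alone, giving 16.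

**Step 3 (kinetic-resolution epoxidation).** The yield is capped near 45% and the ee of an epoxide product depends on the rate ratio. The fallback sets out from 3 and comes back at 4. Resolution and epoxidation are separated: lipase-catalysed acylation (Burkholderia cepacia lipase, vinyl acetate, t-BuOMe, 30 °C, about 52% conversion) acetylates the R enantiomer to the (R)-acetate F3 and leaves the (S)-alcohol F2 in high ee. F2 is then epoxidised as the matched substrate (Ti(OiPr)4 10 mol %, D-(−)-diisopropyl tartrate 12 mol %, t-BuOOH 1.5 equiv, 4 Å sieves, CH2Cl2, −20 °C) to give 4 in near-full conversion.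

## Further compounds

F0 | step 10 | none | none
F1 | step 11 | 7'-phenylsulfanyl derivative of 16 (both C7' epimers) | COc1cc([C@@H](OC(C)=O)[C@@H](COC(C)=O)Oc2ccc(C(Sc3ccccc3)[C@H]3CO[C@H](c4ccc(OS(=O)(=O)c5ccc(C)cc5)c(OC)c4)[C@H]3CO)cc2OC)ccc1OS(=O)(=O)c1ccc(C)cc1
F2 | step 3 | (S)-4-(1-hydroxyprop-2-en-1-yl)-2-methoxyphenyl 4-methylbenzenesulfonate | COc1cc([C@@H](O)C=C)ccc1OS(=O)(=O)c1ccc(C)cc1
F3 | step 3 | (R)-1-[3-methoxy-4-(tosyloxy)phenyl]prop-2-en-1-yl acetate | COc1cc([C@H](OC(C)=O)C=C)ccc1OS(=O)(=O)c1ccc(C)cc1
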